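**Retrosynthetic overview** (heptanoid numbering: C1 = aryl-bearing ring carbon, C3 = ring carbinol, C5 = ring carbon carrying the side chain, C6 = side-chain carbinol, C7 = benzylic CH2)
- Target ⇐ all-equatorial oxan-4-one carrying a C6 benzoate: C3–H by axial hydride addition, then ester cleavage.
- Oxan-4-one ⇐ dehydrozingerone + (R)-α-benzoyloxy aldehyde: C4–C5 aldol, then C1–O 6-endo oxa-Michael (a formal oxa-hetero-Diels–Alder). This forms the only new ring, the oxane.
- (R)-α-Benzoyloxy aldehyde ⇐ 3-(4-hydroxyphenyl)propanal by enamine-catalysed α-benzoyloxylation: C6 is the first stereocenter, set by a chiral amine without any metal.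
- Stereo relay: C6 (catalyst) → C5 (catalyst matched with Felkin control) → C1 (thermodynamic 2,6-cis) → C3 (axial hydride). The phenols stay free throughout.

Assumption: 3-(4-hydroxyphenyl)propanal and dehydrozingerone are bought as catalogue compounds, and the target is exactly the stereoisomer in the SMILES (all-cis 2,4,6-trisubstituted oxane, erythro C5/C6).

**Step 1**
Reactants: 1 3-(4-hydroxyphenyl)propanal
Product: 2 (2R)-1-(4-hydroxyphenyl)-3-oxopropan-2-yl benzoate
Conditions: (R)-2-[diphenyl(trimethylsilyloxy)methyl]pyrrolidine (10 mol%), (PhCO2)2 (1.0 equiv), 1 (1.3 equiv), hydroquinone (10 mol%), THF, 0 °C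
Reagents that add atoms: dibenzoyl peroxide, O=C(OOC(=O)c1ccccc1)c1ccccc1
Why: Enamine-catalysed asymmetric α-benzoyloxylation of an aldehyde: the CPh2(OTMS) group shields one face of the E-anti enamine, so the peroxide oxygen is attacked from the open face and the D-proline-derived catalyst gives the (R)-α-acyloxy aldehyde (about 90–94% ee is usual for 3-arylpropanals); the phenol should be tolerated (hydroquinone, itself a phenol, is a standard additive), and any stray O-benzoylation is erased in step 3.

**Step 2**
Reactants: 2 (2R)-1-(4-hydroxyphenyl)-3-oxopropan-2-yl benzoate; 3 (3E)-4-(4-hydroxy-3-methoxyphenyl)but-3-en-2-one (dehydrozingerone)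
Product: 5 (1R)-1-[(2S,6R)-6-(4-hydroxy-3-methoxyphenyl)-4-oxooxan-2-yl]-2-(4-hydroxyphenyl)ethyl benzoate, via open-chain aldol adduct 4 (not isolated)
Conditions: (R)-5-(pyrrolidin-2-yl)-1H-tetrazole (20 mol%), 3 (2.0 equiv), CHCl3/DMSO 9:1, 4 °C, 48 h; then Amberlyst-15, CH2Cl2, rt
Reagents that add atoms: none
Why: Proposed new method: the secondary amine condenses with the methyl ketone of 3 (its only enolisable position) to give a cross-conjugated 2-amino-diene whose terminal CH2 adds to the aldehyde of 2 through a hydrogen-bonded Houk–List-type transition state (the acidic tetrazole N–H activates the aldehyde), the D-configured catalyst directing attack to the Si face, which is also the face favoured by polar Felkin–Anh control with the C–OBz bond anti to the incoming carbon, so C5 is set (S) in a matched sense (5,6-anti); the iminium ion of adduct 4 and then the sulfonic acid resin promote a reversible 6-endo-trig oxa-Michael addition of the C5 hydroxyl that settles at the 2,6-cis diequatorial oxanone, which fixes C1 (R) and shuts off retro-aldol; the α-branched aldehyde 2 is a poor enamine donor towards a secondary amine and so acts only as acceptor; the closest known reaction types are the amine-catalysed formal oxa-hetero-Diels–Alder (aldol/oxa-Michael) reaction of enones with activated ketones such as isatins or aryl trifluoromethyl ketones and proline-type acetone aldols with chiral α-oxy aldehydes, neither of which has been shown for an enolisable α-acyloxy aldehyde with an electron-rich 4-aryl enone.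

**Step 3**
Reactants: 5 (1R)-1-[(2S,6R)-6-(4-hydroxy-3-methoxyphenyl)-4-oxooxan-2-yl]-2-(4-hydroxyphenyl)ethyl benzoate
Product: 7 (2R,4R,6S)-2-(4-hydroxy-3-methoxyphenyl)-6-[(1R)-1-hydroxy-2-(4-hydroxyphenyl)ethyl]oxan-4-ol, via hydroxy benzoate 6 (not isolated)
Conditions: NaBH4 (1.5 equiv), MeOH/THF 1:1, −40 °C; then K2CO3 (4 equiv), MeOH, rt; aq. NH4Cl
Reagents that add atoms: none
Why: Small-hydride reduction of a chair 2,6-cis-oxan-4-one with both substituents equatorial proceeds by axial attack and gives the equatorial (4R) alcohol, cis to both neighbours, and base-mediated transesterification (Zemplén-type methanolysis) then frees the C6 hydroxyl without touching a stereocenter.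

**Compound list**
1 | 3-(4-hydroxyphenyl)propanal | O=CCCc1ccc(O)cc1 | starting material
2 | (2R)-1-(4-hydroxyphenyl)-3-oxopropan-2-yl benzoate | O=C[C@H](OC(=O)c1ccccc1)Cc1ccc(O)cc1 | intermediate
3 | (3E)-4-(4-hydroxy-3-methoxyphenyl)but-3-en-2-one (dehydrozingerone) | COc1cc(/C=C/C(C)=O)ccc1O | starting material
4 | open-chain aldol adduct, (2R,3S,6E)-3-hydroxy-7-(4-hydroxy-3-methoxyphenyl)-1-(4-hydroxyphenyl)-5-oxohept-6-en-2-yl benzoate | COc1cc(/C=C/C(=O)C[C@H](O)[C@H](OC(=O)c2ccccc2)Cc2ccc(O)cc2)ccc1O | intermediate
5 | (1R)-1-[(2S,6R)-6-(4-hydroxy-3-methoxyphenyl)-4-oxooxan-2-yl]-2-(4-hydroxyphenyl)ethyl benzoate | COc1cc([C@H]2CC(=O)C[C@@H]([C@H](OC(=O)c3ccccc3)Cc3ccc(O)cc3)O2)ccc1O | intermediate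
6 | hydroxy benzoate, (1R)-1-[(2S,4R,6R)-4-hydroxy-6-(4-hydroxy-3-methoxyphenyl)oxan-2-yl]-2-(4-hydroxyphenyl)ethyl benzoate | COc1cc([C@H]2C[C@@H](O)C[C@@H]([C@H](OC(=O)c3ccccc3)Cc3ccc(O)cc3)O2)ccc1O | intermediate
7 | (2R,4R,6S)-2-(4-hydroxy-3-methoxyphenyl)-6-[(1R)-1-hydroxy-2-(4-hydroxyphenyl)ethyl]oxan-4-ol | COc1cc([C@H]2C[C@@H](O)C[C@@H]([C@H](O)Cc3ccc(O)cc3)O2)ccc1O | target

**Total step count:** 3 (three isolations; steps 2 and 3 each run two stages in one flask).
**Longest linear sequence:** 3 (1 → 2 → 5 → 7).

**Steps most likely to fail, with fallbacks**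

1. Step 2 (the proposed new step).
   - Risks: slow enamine formation from the push–pull enone; dehydration of 4; 1,2-benzoate shift followed by β-elimination; erosion at C6 through enamine formation from 2. The minor (S)-enantiomer of 2 is mismatched and should go mainly to separable diastereomers, so the ee of 5 should exceed that of 2.
   - Fallback (known chemistry): sets out from 2 and 3 and comes back at 5. Compound 3 is converted with Me3SiOTf and Et3N (CH2Cl2, 0 °C) into the bis-silyl dienol ether trimethyl({2-methoxy-4-[(1E)-3-[(trimethylsilyl)oxy]buta-1,3-dien-1-yl]phenoxy})silane F3. F3 is added to 2 in a Mukaiyama aldol reaction (BF3·OEt2, CH2Cl2, −78 °C; NaHCO3 quench, then aqueous citric acid to cleave the aryl silyl ether). Polar Felkin–Anh control by the α-benzoyloxy group gives the 5,6-anti adduct 4, which is now isolated and freed from the minor syn isomer. Amberlyst-15 in CH2Cl2 at rt then closes the ring to the cis-oxanone 5.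

2. Step 1.
   - Risks: the free phenol interfering with the peroxide or the catalyst; modest ee; lability of 2 on silica.
   - Fallback: sets out from 1 and comes back at 2. The route stops being protecting-group-free here: 1 is silylated (t-BuMe2SiCl, imidazole, DMF) to 3-{4-[(tert-butyldimethylsilyl)oxy]phenyl}propanal F1, an aldehyde of the type for which the oxidation is established. The same benzoyloxylation gives (2R)-1-{4-[(tert-butyldimethylsilyl)oxy]phenyl}-3-oxopropan-2-yl benzoate F2. HF·pyridine (THF, 0 °C) removes the aryl silyl ether to give 2.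

3. Step 3.
   - Risks: incomplete selectivity at C3; slow methanolysis with two phenoxides present; base-induced opening of the 4-hydroxybenzylic ether through a quinone methide.
   - Fallback: sets out from 5 and comes back at 7, and makes no new compound (entry F0). The two events are decoupled and the ester is removed by hydride instead of alkoxide. NaBH4 (MeOH/THF, −40 °C) gives 6, which is isolated and freed from any C3 epimer. i-Bu2AlH (6 equiv, CH2Cl2, −78 to 0 °C) then cleaves the benzoate reductively to give 7.

**Further compounds**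
F1 | step 1 | 3-{4-[(tert-butyldimethylsilyl)oxy]phenyl}propanal | O=CCCc1ccc(O[Si](C)(C)C(C)(C)C)cc1
F2 | step 1 | (2R)-1-{4-[(tert-butyldimethylsilyl)oxy]phenyl}-3-oxopropan-2-yl benzoate | O=C[C@H](OC(=O)c1ccccc1)Cc1ccc(O[Si](C)(C)C(C)(C)C)cc1
F3 | step 2 | trimethyl({2-methoxy-4-[(1E)-3-[(trimethylsilyl)oxy]buta-1,3-dien-1-yl]phenoxy})silane | COc1cc(/C=C/C(=C)O[Si](C)(C)C)ccc1O[Si](C)(C)C
F0 | step 3 | none | none
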